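**Assumption:** the SMILES has no stereocentre and no double bond with E/Z isomers (the chromene alkene is ring-locked, the prenyl alkene carries two methyls). The target is therefore achiral and no enantiocontrol is needed.

## Retrosynthetic overview
1. Dione C=O next to ring B ⇒ a new C–O bond made from water at the benzylic CH2 of the pyrano-deoxybenzoin, through an acyl para-quinone methide (last step, new method).
2. Pyran ring C (closing bond O–CMe2, oxa-6π) ⇒ 3-prenyl-2,4-dihydroxy-6-methoxydeoxybenzoin + prenal. C3 is blocked and C6 carries OMe, so only C5 and the 4-OH can close the ring.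
3. Prenyl group ⇒ C3-selective nuclear prenylation with prenyl bromide.
4. Deoxybenzoin ⇒ Houben–Hoesch union of 5-methoxyresorcinol and 4-hydroxyphenylacetonitrile.
5. Ring order: rings A and B are bought, and ring C is the only ring formed (step 3). No protecting groups are used.

## Route

**Step 1**
Reactants: 1 5-methoxyresorcinol; 2 4-hydroxyphenylacetonitrile
Product: 4 1-(2,4-dihydroxy-6-methoxyphenyl)-2-(4-hydroxyphenyl)ethan-1-one, via ketiminium chloride 3 (not isolated)
Conditions: ZnCl2 (0.5 equiv), HCl (g), Et2O, 0 °C, 24 h; then H2O, reflux, 2 h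
Reagents that add atoms: 4-hydroxyphenylacetonitrile 2, N#CCc1ccc(O)cc1; water, O
Why: Houben–Hoesch acylation, in which the HCl/ZnCl2-activated nitrile attacks the phloroglucinol-type ring mainly at C4 of 1 (para to one OH, two equivalent sites against one at C2), the monophenol ring of 2 is too unreactive to compete, hot water hydrolyses salt 3 to ketone 4, the minor 2,6-dihydroxy-4-methoxy isomer is removed by crystallisation, and no stereocentre is formed.

**Step 2**
Reactants: 4 1-(2,4-dihydroxy-6-methoxyphenyl)-2-(4-hydroxyphenyl)ethan-1-one; 5 prenyl bromide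
Product: 6 1-[2,4-dihydroxy-6-methoxy-3-(3-methylbut-2-en-1-yl)phenyl]-2-(4-hydroxyphenyl)ethan-1-one
Conditions: KOH (1.05 equiv), 5 (1.0 equiv), H2O–MeOH 4:1, 0 °C to rt
Reagents that add atoms: prenyl bromide 5, CC(C)=CCBr
Why: Nuclear (C-)prenylation of an ambident phenoxide in a protic medium, where one equivalent of base ionises only the most acidic 4-OH (a vinylogous acid), hydrogen bonding to the phenoxide oxygen diverts the soft allylic bromide to carbon, C3 between the two oxygens is the most nucleophilic carbon, and the un-ionised 4'-OH and the CH2 stay untouched; no stereocentre is formed.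

**Step 3**
Reactants: 6 1-[2,4-dihydroxy-6-methoxy-3-(3-methylbut-2-en-1-yl)phenyl]-2-(4-hydroxyphenyl)ethan-1-one; 7 prenal (3-methylbut-2-enal)
Product: 9 1-[7-hydroxy-5-methoxy-2,2-dimethyl-8-(3-methylbut-2-en-1-yl)-2H-chromen-6-yl]-2-(4-hydroxyphenyl)ethan-1-one, via vinyl ortho-quinone methide 8 (not isolated)
Conditions: 7 (2.0 equiv), Ca(OH)2 (1.0 equiv), MeOH, Ar, rt, 48 h
Reagents that add atoms: prenal 7, CC(C)=CC=O
Why: Calcium-phenoxide aldol at the only free ring carbon (C5), dehydration to 8 and irreversible oxa-6π electrocyclisation (formal 3+3 chromenylation) can close only onto the 4-oxygen because the other neighbour is OMe, while any aldol at the ketone CH2 is reversible at rt and has no such sink; no stereocentre is formed.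

**Step 4**
Reactants: 9 1-[7-hydroxy-5-methoxy-2,2-dimethyl-8-(3-methylbut-2-en-1-yl)-2H-chromen-6-yl]-2-(4-hydroxyphenyl)ethan-1-one
Product: 12 derrisdione A, via acyl para-quinone methide 10 (not isolated), via benzoin 11 (not isolated)
Conditions: 3,3',5,5'-tetra-tert-butyl-4,4'-diphenoquinone (DPQ, 2.2 equiv), Cs2CO3 (3 equiv), degassed THF–H2O 5:1, Ar, 25 °C, slow addition of 9 to the oxidant; aq. citric acid work-up
Reagents that add atoms: water, O
Why: Proposed new method: a redox-gated dehydrogenative 1,6-hydration of a 4-hydroxybenzyl ketone, in which the enolate/4'-phenoxide of 9 is a vinylogous hydroquinone and the only site reducing enough to pass two electrons to the mild, poorly hydride-accepting quinone DPQ, giving 10; water then adds 1,6 at the former CH2 carbon to make the new C–O bond (11), and the enediolate of 11 is oxidised by the second equivalent of DPQ to the dione, while the prenyl group, the chromene alkene and the simple phenoxides lie outside this redox window, excluding O2 and peroxide avoids C–C cleavage of the dione, and the transient stereocentre of 11 is erased; the closest known reaction types are DDQ oxidation of 4-hydroxy- or 4-alkoxybenzylic C–H bonds in wet solvent, flavoenzyme hydroxylation of 4-alkylphenols through quinone methides, base/O2 oxidation of deoxybenzoins to benzils, and DPQ as terminal oxidant in carbene catalysis.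

## Compound list
1 | 5-methoxyresorcinol (3,5-dihydroxyanisole) | COc1cc(O)cc(O)c1 | starting material
2 | 4-hydroxyphenylacetonitrile | N#CCc1ccc(O)cc1 | starting material
3 | 1-(2,4-dihydroxy-6-methoxyphenyl)-2-(4-hydroxyphenyl)ethan-1-iminium chloride | COc1cc(O)cc(O)c1C(=[NH2+])Cc1ccc(O)cc1.[Cl-] | intermediate
4 | 1-(2,4-dihydroxy-6-methoxyphenyl)-2-(4-hydroxyphenyl)ethan-1-one | COc1cc(O)cc(O)c1C(=O)Cc1ccc(O)cc1 | intermediate
5 | prenyl bromide (1-bromo-3-methylbut-2-ene) | CC(C)=CCBr | starting material
6 | 1-[2,4-dihydroxy-6-methoxy-3-(3-methylbut-2-en-1-yl)phenyl]-2-(4-hydroxyphenyl)ethan-1-one | COc1cc(O)c(CC=C(C)C)c(O)c1C(=O)Cc1ccc(O)cc1 | intermediate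
7 | prenal (3-methylbut-2-enal) | CC(C)=CC=O | starting material
8 | (6Z)-3-hydroxy-4-[(4-hydroxyphenyl)acetyl]-5-methoxy-6-(3-methylbut-2-en-1-ylidene)-2-(3-methylbut-2-en-1-yl)cyclohexa-2,4-dien-1-one | O=C1C(CC=C(C)C)=C(O)C(C(=O)Cc2ccc(O)cc2)=C(OC)/C1=C/C=C(C)C | intermediate
9 | 1-[7-hydroxy-5-methoxy-2,2-dimethyl-8-(3-methylbut-2-en-1-yl)-2H-chromen-6-yl]-2-(4-hydroxyphenyl)ethan-1-one | COc1c2c(c(CC=C(C)C)c(O)c1C(=O)Cc1ccc(O)cc1)OC(C)(C)C=C2 | intermediate
10 | 4-{2-[7-hydroxy-5-methoxy-2,2-dimethyl-8-(3-methylbut-2-en-1-yl)-2H-chromen-6-yl]-2-oxoethylidene}cyclohexa-2,5-dien-1-one | COc1c2c(c(CC=C(C)C)c(O)c1C(=O)C=C1C=CC(=O)C=C1)OC(C)(C)C=C2 | intermediate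
11 | 2-hydroxy-1-[7-hydroxy-5-methoxy-2,2-dimethyl-8-(3-methylbut-2-en-1-yl)-2H-chromen-6-yl]-2-(4-hydroxyphenyl)ethan-1-one (racemic) | COc1c2c(c(CC=C(C)C)c(O)c1C(=O)C(O)c1ccc(O)cc1)OC(C)(C)C=C2 | intermediate
12 | derrisdione A, 1-[7-hydroxy-5-methoxy-2,2-dimethyl-8-(3-methylbut-2-en-1-yl)-2H-chromen-6-yl]-2-(4-hydroxyphenyl)ethane-1,2-dione (achiral) | COc1c2c(c(CC=C(C)C)c(O)c1C(=O)C(=O)c1ccc(O)cc1)OC(C)(C)C=C2 | target

**Total step count:** 4
**Longest linear sequence:** 4 (1 → 4 → 6 → 9 → 12)

## Three steps most likely to fail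

**Step 4 (new method).**
- Risks:
  - enolisation of the already anionic substrate may be slow;
  - the captodative radical may dimerise, or the enolate may add to 10 (hence dilution and inverse addition);
  - the 7-OH/prenyl pair may undergo slow dehydrogenation.
- Capture of 10 by the neighbouring 7-phenoxide instead of water is not a dead end. That adduct is again a vinylogous hydroquinone, and the same oxidant and water carry it to the ring-chain tautomer of 12.
- The fallback uses known chemistry: electrophilic enolate hydroxylation followed by alcohol oxidation on a protected phenol. It sets out from 9 and comes back at 12.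
  - TBSCl and imidazole (DMF, 0 °C) silylate only the unhindered 4'-OH, because the chelated, flanked 7-OH does not react. This gives the 4'-O-tert-butyldimethylsilyl deoxybenzoin F1.
  - Double deprotonation with KN(SiMe3)2 (2.2 equiv, THF, −78 °C), then 2-(phenylsulfonyl)-3-phenyloxaziridine, gives the racemic silylated benzoin F2.
  - Activated MnO2 (CH2Cl2, rt) gives the silylated benzil F3.
  - Bu4NF/AcOH (THF, 0 °C) releases 12.

**Step 2 (C-prenylation).**
- Risks: O-prenylation, attack at C5, double prenylation and a modest yield.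
- The fallback replaces phenoxide alkylation by halogenation and cross-coupling. It sets out from 4 and comes back at 6.
  - I2/HIO3 (aq. EtOH, rt, one equivalent of electrophilic iodine) iodinates the most activated carbon between the two hydroxyls. This gives the 3-iodo deoxybenzoin F4.
  - Stille coupling with tributyl(3-methylbut-2-en-1-yl)stannane (Pd(PPh3)4 5 mol %, LiCl, DMF, 80 °C) delivers the linear prenyl compound 6.

**Step 3 (chromenylation).**
- Risks: sluggish reaction at C5, or condensation of prenal at the ketone CH2 followed by closure to a 2-substituted isoflavanone.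
- The fallback makes the aryl–O–CMe2 bond first and forms the C–C bond by rearrangement. It sets out from 6 and comes back at 9.
  - 3-Chloro-3-methylbut-1-yne, CuCl2·2H2O (1 mol %) and 1,8-diazabicyclo[5.4.0]undec-7-ene (1.05 equiv) in MeCN at 0 °C alkylate the most acidic 4-OH. This gives the aryl 1,1-dimethylpropargyl ether F5.
  - Heating in xylenes at 140 °C triggers propargyl Claisen rearrangement to C5, a 1,5-H shift and oxa-6π closure to 9.

## Further compounds
F1 | step 4 | 2-{4-[(tert-butyldimethylsilyl)oxy]phenyl}-1-[7-hydroxy-5-methoxy-2,2-dimethyl-8-(3-methylbut-2-en-1-yl)-2H-chromen-6-yl]ethan-1-one | COc1c2c(c(CC=C(C)C)c(O)c1C(=O)Cc1ccc(O[Si](C)(C)C(C)(C)C)cc1)OC(C)(C)C=C2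
F2 | step 4 | 2-{4-[(tert-butyldimethylsilyl)oxy]phenyl}-2-hydroxy-1-[7-hydroxy-5-methoxy-2,2-dimethyl-8-(3-methylbut-2-en-1-yl)-2H-chromen-6-yl]ethan-1-one (racemic) | COc1c2c(c(CC=C(C)C)c(O)c1C(=O)C(O)c1ccc(O[Si](C)(C)C(C)(C)C)cc1)OC(C)(C)C=C2
F3 | step 4 | 1-{4-[(tert-butyldimethylsilyl)oxy]phenyl}-2-[7-hydroxy-5-methoxy-2,2-dimethyl-8-(3-methylbut-2-en-1-yl)-2H-chromen-6-yl]ethane-1,2-dione | COc1c2c(c(CC=C(C)C)c(O)c1C(=O)C(=O)c1ccc(O[Si](C)(C)C(C)(C)C)cc1)OC(C)(C)C=C2
F4 | step 2 | 1-(2,4-dihydroxy-3-iodo-6-methoxyphenyl)-2-(4-hydroxyphenyl)ethan-1-one | COc1cc(O)c(I)c(O)c1C(=O)Cc1ccc(O)cc1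
F5 | step 3 | 1-[2-hydroxy-6-methoxy-4-(2-methylbut-3-yn-2-yloxy)-3-(3-methylbut-2-en-1-yl)phenyl]-2-(4-hydroxyphenyl)ethan-1-one | COc1cc(OC(C)(C)C#C)c(CC=C(C)C)c(O)c1C(=O)Cc1ccc(O)cc1
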